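**Plan** (numbering: C1 quaternary fusion carbon with CH3, C2/C3 ring-A CH2, C4 isopropyl carbinol, C5 fusion CH, C6 benzoyloxy carbon, C7 CH2, C8(CH3)=C9, C10 angeloyloxy carbon; ring A = C1–C5, ring B = C1, C5–C10)
Retrosynthesis: cut the C10–O angelate (formed with inversion) and the C6–O benzoate, take C8=C9 and both carbinols back to a C6/C10 diketone, then cut C1–C5 and C8–C9 together; in the open chain cut C6–C7 (propenyl addition) and C3–C4 (sp3–sp2 coupling).
Enabling feature: C10 is a ketone-level carbon between quaternary C1 and C9, and C6 carries oxygen next to C5, so ring B is the adduct of a 2-oxyallyl cation C9–C10–C1 with a 2-siloxydiene C5=C6(OSi)–C7=C8; the C2–C3–C4 tether makes the C1–C5 bond close ring A.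
Forward: the chain is assembled by Negishi coupling, epoxidation/hydride opening and propenyl addition; both ketones are enol-silylated (no base distinguishes them), and silver-promoted ionisation of the tertiary chloride closes ring A and ring B in one operation; C6 and C10 are then adjusted and acylated.
Stereochemistry: C4 from tartrate-controlled Sharpless epoxidation; C1 and C5 from the cycloaddition under control of C4; C6 from a C4-hydroxyl-directed reduction; C10 from hydride attack anti to the C1 methyl followed by Mitsunobu inversion.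

Key step: step 16

Remark: C1 is carried as both configurations up to 20, as are C6 in 16 and C8 in 22–26; all three later become sp2 or cationic, so the mixtures converge. Acyclic compounds carry IUPAC locants; bicyclic compounds carry the C1–C10 numbering above.

Step 1
Reactants: 1 3-methylbut-1-yne
Product: 2 ethyl 4-methylpent-2-ynoate
Conditions: n-BuLi, THF, −78 °C; ClCO2Et, −78 → 0 °C
Reagents that add atoms: ethyl chloroformate CCOC(=O)Cl
Why: Lithiation of the terminal alkyne and C-acylation of the acetylide with a chloroformate (acetylide acylation) is a standard route to 2-ynoates.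

Step 2
Reactants: 2 ethyl 4-methylpent-2-ynoate
Product: 3 ethyl (2Z)-3-iodo-4-methylpent-2-enoate
Conditions: NaI, AcOH, 110 °C
Reagents that add atoms: sodium iodide [Na+].[I-]
Why: Conjugate hydroiodination of a 2-ynoate with NaI in AcOH is anti-selective and should give the (Z)-β-iodo enoate, which fixes the geometry of the later trisubstituted alkene.

Step 3
Reactants: 4 3-acetyl-3-methyloxolan-2-one
Product: 5 5-bromo-3-methylpentan-2-one
Conditions: 48% aq. HBr, 100 °C
Reagents that add atoms: hydrogen bromide Br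
Why: Bromide opens the protonated lactone at the O–CH2 carbon and the resulting β-keto acid decarboxylates (acidic ring opening–decarboxylation of an α-acyl butyrolactone), leaving C1 as an inconsequential stereocentre.

Step 4
Reactants: 5 5-bromo-3-methylpentan-2-one
Product: 6 2-(4-bromobutan-2-yl)-2-methyl-1,3-dioxolane
Conditions: ethane-1,2-diol, p-TsOH (cat.), toluene, reflux, Dean–Stark
Reagents that add atoms: ethane-1,2-diol OCCO
Why: Acid-catalysed ketalisation with azeotropic removal of water masks the ketone for the organometallic and hydride steps.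

Step 5
Reactants: 6 2-(4-bromobutan-2-yl)-2-methyl-1,3-dioxolane; 3 ethyl (2Z)-3-iodo-4-methylpent-2-enoate
Product: 8 ethyl (2E)-6-(2-methyl-1,3-dioxolan-2-yl)-3-(propan-2-yl)hept-2-enoate, via alkylzinc bromide 7 (not isolated)
Conditions: Zn dust, LiCl, THF, 45 °C; then 3, Pd(PPh3)4 (3 mol %), THF, 45 °C
Reagents that add atoms: none
Why: LiCl-mediated zinc insertion into the primary bromide and Negishi sp3–sp2 cross-coupling, which retains the iodoalkene geometry, should give the (E)-enoate with the alkyl chain cis to the ester.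

Step 6
Reactants: 8 ethyl (2E)-6-(2-methyl-1,3-dioxolan-2-yl)-3-(propan-2-yl)hept-2-enoate
Product: 9 (2E)-6-(2-methyl-1,3-dioxolan-2-yl)-3-(propan-2-yl)hept-2-en-1-ol
Conditions: iBu2AlH (2.2 equiv), CH2Cl2, −78 °C; Rochelle salt
Reagents that add atoms: none
Why: 1,2-Reduction of the α,β-unsaturated ester by the aluminium hydride at low temperature gives the allylic alcohol without touching the ketal.

Step 7
Reactants: 9 (2E)-6-(2-methyl-1,3-dioxolan-2-yl)-3-(propan-2-yl)hept-2-en-1-ol
Product: 10 {(2R,3R)-3-[3-(2-methyl-1,3-dioxolan-2-yl)butyl]-3-(propan-2-yl)oxiran-2-yl}methanol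
Conditions: Ti(OiPr)4 (10 mol %), D-(−)-diethyl tartrate (12 mol %), tBuOOH, 4 Å MS, CH2Cl2, −20 °C
Reagents that add atoms: tert-butyl hydroperoxide CC(C)(C)OO
Why: Sharpless asymmetric epoxidation of a 3,3-disubstituted (E)-allylic alcohol, a good substrate class; D-(−)-tartrate delivers oxygen to the face that makes the quaternary epoxide carbon (future C4) R.

Step 8
Reactants: 10 {(2R,3R)-3-[3-(2-methyl-1,3-dioxolan-2-yl)butyl]-3-(propan-2-yl)oxiran-2-yl}methanol
Product: 11 (3S)-6-(2-methyl-1,3-dioxolan-2-yl)-3-(propan-2-yl)heptane-1,3-diol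
Conditions: NaAlH2(OCH2CH2OMe)2, THF, 0 °C → rt
Reagents that add atoms: none
Why: Regioselective hydride opening of a 2,3-epoxy alcohol, with intramolecular delivery from the alkoxyaluminate to the epoxide CH (future C5), gives the 1,3-diol and leaves the tertiary C–O bond and thus the C4 configuration untouched.

Step 9
Reactants: 11 (3S)-6-(2-methyl-1,3-dioxolan-2-yl)-3-(propan-2-yl)heptane-1,3-diol
Product: 12 (3S)-6-(2-methyl-1,3-dioxolan-2-yl)-3-(propan-2-yl)-1,3-bis(triethylsilyloxy)heptane
Conditions: TESOTf (2.4 equiv), 2,6-lutidine, CH2Cl2, −78 → 0 °C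
Reagents that add atoms: triethylsilyl triflate CC[Si](CC)(CC)OS(=O)(=O)C(F)(F)F
Why: A silyl triflate with 2,6-lutidine silylates both the primary and the hindered tertiary hydroxyl (silyl ether formation).

Step 10
Reactants: 12 (3S)-6-(2-methyl-1,3-dioxolan-2-yl)-3-(propan-2-yl)-1,3-bis(triethylsilyloxy)heptane
Product: 13 (3S)-6-(2-methyl-1,3-dioxolan-2-yl)-3-(propan-2-yl)-3-(triethylsilyloxy)heptanal
Conditions: (COCl)2, DMSO, CH2Cl2, −78 → −30 °C; Et3N, −78 → 0 °C
Reagents that add atoms: none
Why: Under Swern conditions a primary triethylsilyl ether is cleaved and oxidised directly to the aldehyde while the hindered tertiary silyl ether survives (Swern oxidation of a primary silyl ether).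

Step 11
Reactants: 13 (3S)-6-(2-methyl-1,3-dioxolan-2-yl)-3-(propan-2-yl)-3-(triethylsilyloxy)heptanal; 14 (1E)-1-bromoprop-1-ene
Product: 16 (2E,6S)-9-(2-methyl-1,3-dioxolan-2-yl)-6-(propan-2-yl)-6-(triethylsilyloxy)dec-2-en-4-ol, via (E)-propenyllithium 15 (not isolated)
Conditions: 14, t-BuLi (2 equiv), Et2O, −78 °C; then 13, −78 °C
Reagents that add atoms: none
Why: Bromine–lithium exchange retains the (E) geometry and the alkenyllithium adds 1,2 to the aldehyde; the new carbinol centre forms as both epimers and is oxidised in the next step.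

Step 12
Reactants: 16 (2E,6S)-9-(2-methyl-1,3-dioxolan-2-yl)-6-(propan-2-yl)-6-(triethylsilyloxy)dec-2-en-4-ol
Product: 17 (2E,6S)-9-(2-methyl-1,3-dioxolan-2-yl)-6-(propan-2-yl)-6-(triethylsilyloxy)dec-2-en-4-one
Conditions: Dess–Martin periodinane, NaHCO3, CH2Cl2, rt
Reagents that add atoms: none
Why: Dess–Martin oxidation of the secondary allylic alcohol gives the (E)-propenyl ketone under neutral conditions.

Step 13
Reactants: 17 (2E,6S)-9-(2-methyl-1,3-dioxolan-2-yl)-6-(propan-2-yl)-6-(triethylsilyloxy)dec-2-en-4-one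
Product: 18 (6S,9E)-3-methyl-6-(propan-2-yl)-6-(triethylsilyloxy)undec-9-ene-2,8-dione
Conditions: PPTS (0.2 equiv), acetone/H2O (10:1), 45 °C
Reagents that add atoms: water O
Why: Mild acid-catalysed ketal hydrolysis frees the methyl ketone, and a tertiary triethylsilyl ether is stable to PPTS.

Step 14
Reactants: 18 (6S,9E)-3-methyl-6-(propan-2-yl)-6-(triethylsilyloxy)undec-9-ene-2,8-dione
Product: 19 (6S,9E)-3-chloro-3-methyl-6-(propan-2-yl)-6-(triethylsilyloxy)undec-9-ene-2,8-dione
Conditions: SO2Cl2 (1.05 equiv), CH2Cl2, 0 °C, dark; N2 purge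
Reagents that add atoms: sulfuryl chloride O=S(=O)(Cl)Cl
Why: α-Chlorination of a ketone with SO2Cl2 runs through the more substituted enol (C10=C1), so the tertiary chloride should form, while the conjugated ketone enolises slowly toward its neopentylic C5 methylene and its electron-poor alkene does not add chlorine in the dark.

Step 15
Reactants: 19 (6S,9E)-3-chloro-3-methyl-6-(propan-2-yl)-6-(triethylsilyloxy)undec-9-ene-2,8-dione
Product: 20 (6R,7Z,9E)-2,8-bis(tert-butyldimethylsilyloxy)-3-chloro-3-methyl-6-(propan-2-yl)-6-(triethylsilyloxy)undeca-1,7,9-triene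
Conditions: LiN(iPr)2 (2.3 equiv), THF, −78 °C, 15 min; TBSOTf (2.4 equiv), −78 °C; Et3N, pentane work-up
Reagents that add atoms: tert-butyldimethylsilyl triflate CC(C)(C)[Si](C)(C)OS(=O)(=O)C(F)(F)F
Why: Kinetic deprotonation at the methyl group of the chloro ketone and at the α′-methylene C5 of the enone, then O-silylation (kinetic silyl enol ether formation), gives the 2-siloxyallyl chloride and the cross-conjugated (Z)-siloxydiene, Z because the bulky C4 group avoids the propenyl group in the enolate.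

Step 16
Reactants: 20 (6R,7Z,9E)-2,8-bis(tert-butyldimethylsilyloxy)-3-chloro-3-methyl-6-(propan-2-yl)-6-(triethylsilyloxy)undeca-1,7,9-triene
Product: 22 (1S,4R,5S)-6-(tert-butyldimethylsilyloxy)-1,8-dimethyl-4-(propan-2-yl)-4-(triethylsilyloxy)bicyclo[5.3.0]dec-6-en-10-one (trans-fused, C8 epimers), via siloxyallyl cation 21 (not isolated)
Conditions: AgClO4 (1.2 equiv), 2,6-di-tert-butyl-4-methylpyridine (0.5 equiv), CH2Cl2/MeNO2 (4:1), 0.005 M, −40 → 0 °C; aq. NaHCO3
Reagents that add atoms: none
Why: AgClO4 abstracts the tertiary allylic chloride to give the 2-siloxyallyl cation 21 (C9–C10–C1), which adds across the tethered 2-siloxydiene (C5 to C8), in concert or by attack of the enol-ether terminus C5 on C1 followed by closure of C9 onto C8, and loss of the silyl group from the C10 oxocarbenium leaves the C10 ketone beside the C6 silyl enol ether. The closest known reaction types are the (4+3) cycloaddition of silver-generated 2-siloxyallyl cations with dienes and the intramolecular oxyallyl cation–diene (4+3) route to bicyclo[5.3.0]decenones. Ring A closes through C1–C5 as a five-membered ring in a 5-exo mode fixed by the three-atom tether, and ring B closes through C8–C9 as the seven-membered ring of the (4+3) event itself. C5 is set by C4, the cation adding to the diene face that puts the C5–C6 bond cis to the C4 silyloxy group and trans to the bulkier isopropyl group, and C1 is set by an extended transition state in which C10 points away from the diene, which gives the trans fusion (C1 methyl trans to H5). The step needs ionisation of C–Cl in preference to the allylic C4–O bond and complete (4+3) closure rather than (3+2) or open-chain capture, which the halophilic silver salt, low temperature, short tether and high dilution are meant to secure. C8 may form as either epimer and becomes sp2 in step 21.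

Step 17
Reactants: 22 (1S,4R,5S)-6-(tert-butyldimethylsilyloxy)-1,8-dimethyl-4-(propan-2-yl)-4-(triethylsilyloxy)bicyclo[5.3.0]dec-6-en-10-one
Product: 23 (1S,4R,5R)-4-hydroxy-1,8-dimethyl-4-(propan-2-yl)bicyclo[5.3.0]decane-6,10-dione
Conditions: 48% aq. HF/MeCN (1:19), 0 °C → rt
Reagents that add atoms: none
Why: HF protonates the silyl enol ether at C7 (enol ether hydrolysis) and cleaves the tertiary silyl ether (fluoride-mediated desilylation), so C5 is not touched and the β-hydroxy ketone is released without base that could open ring A by retro-aldol reaction.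

Step 18
Reactants: 23 (1S,4R,5R)-4-hydroxy-1,8-dimethyl-4-(propan-2-yl)bicyclo[5.3.0]decane-6,10-dione
Product: 24 (1S,4R,5S,6S)-4,6-dihydroxy-1,8-dimethyl-4-(propan-2-yl)bicyclo[5.3.0]decan-10-one
Conditions: Me4NBH(OAc)3, MeCN/AcOH (1:1), −25 °C
Reagents that add atoms: none
Why: Evans–Saksena reduction: the C4 hydroxyl binds boron and delivers hydride intramolecularly to the face of the C6 ketone it overlooks, which sets 6S with the new hydroxyl cis to H5, and the isolated C10 ketone is not reduced by this reagent.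

Step 19
Reactants: 24 (1S,4R,5S,6S)-4,6-dihydroxy-1,8-dimethyl-4-(propan-2-yl)bicyclo[5.3.0]decan-10-one
Product: 25 (1S,4R,5S,6S)-4-hydroxy-1,8-dimethyl-10-oxo-4-(propan-2-yl)bicyclo[5.3.0]decan-6-yl benzoate
Conditions: BzCl, pyridine, DMAP (cat.), CH2Cl2, 0 °C → rt
Reagents that add atoms: benzoyl chloride O=C(Cl)c1ccccc1
Why: DMAP-catalysed acylation is selective for the secondary C6 hydroxyl because the tertiary C4 hydroxyl is too hindered to react.

Step 20
Reactants: 25 (1S,4R,5S,6S)-4-hydroxy-1,8-dimethyl-10-oxo-4-(propan-2-yl)bicyclo[5.3.0]decan-6-yl benzoate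
Product: 26 (1S,4R,5S,6S)-1,8-dimethyl-4-(propan-2-yl)-4,10-bis(trimethylsilyloxy)bicyclo[5.3.0]dec-9-en-6-yl benzoate
Conditions: TMSOTf (2.5 equiv), Et3N, CH2Cl2, 0 °C
Reagents that add atoms: trimethylsilyl triflate C[Si](C)(C)OS(=O)(=O)C(F)(F)F
Why: Soft enolisation (silyl enol ether formation) can only go toward C9 because C1 is quaternary, the benzoate tolerates the amine base, and the tertiary hydroxyl is silylated at the same time.

Step 21
Reactants: 26 (1S,4R,5S,6S)-1,8-dimethyl-4-(propan-2-yl)-4,10-bis(trimethylsilyloxy)bicyclo[5.3.0]dec-9-en-6-yl benzoate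
Product: 28 (1S,4R,5S,6S)-4-hydroxy-1,8-dimethyl-10-oxo-4-(propan-2-yl)bicyclo[5.3.0]dec-8-en-6-yl benzoate, via silyl ether enone 27 (not isolated)
Conditions: Pd(OAc)2 (1.1 equiv), MeCN, rt; then 1 M HCl, THF, 0 °C
Reagents that add atoms: none
Why: Saegusa–Ito oxidation: the silyl enol ether gives a divalent palladium enolate at C9 that loses the C8 hydrogen by β-hydride elimination, placing the double bond at C8=C9 and erasing the C8 stereocentre, and the acidic work-up removes the labile tertiary trimethylsilyl ether.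

Step 22
Reactants: 28 (1S,4R,5S,6S)-4-hydroxy-1,8-dimethyl-10-oxo-4-(propan-2-yl)bicyclo[5.3.0]dec-8-en-6-yl benzoate
Product: 29 (1S,4R,5S,6S,10S)-4,10-dihydroxy-1,8-dimethyl-4-(propan-2-yl)bicyclo[5.3.0]dec-8-en-6-yl benzoate
Conditions: NaBH4, CeCl3·7H2O, MeOH, −78 → −40 °C
Reagents that add atoms: none
Why: Luche 1,2-reduction of the enone; hydride should enter anti to the pseudoaxial C1 methyl, as in reductions of ketones next to an angular methyl group, giving the 10S alcohol with the hydroxyl cis to that methyl.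

Step 23
Reactants: 29 (1S,4R,5S,6S,10S)-4,10-dihydroxy-1,8-dimethyl-4-(propan-2-yl)bicyclo[5.3.0]dec-8-en-6-yl benzoate; 30 angelic acid, (2Z)-2-methylbut-2-enoic acid
Product: 31 CNP0397959.1, (1S,4R,5S,6S,10R)-4-hydroxy-1,8-dimethyl-10-[(2Z)-2-methylbut-2-enoyloxy]-4-(propan-2-yl)bicyclo[5.3.0]dec-8-en-6-yl benzoate
Conditions: PPh3, DIAD, toluene, 0 °C → rt
Reagents that add atoms: none
Why: Mitsunobu esterification displaces the activated C10 oxygen by angelate in an SN2 step with inversion (nucleophile entering anti to the C1 methyl), which sets 10R; the acid is never activated as an acyl donor, so its Z double bond should survive, and the tertiary hydroxyl does not react.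

**Compound list**
1 | 3-methylbut-1-yne | CC(C)C#C | starting material
2 | ethyl 4-methylpent-2-ynoate | CCOC(=O)C#CC(C)C | intermediate
3 | ethyl (2Z)-3-iodo-4-methylpent-2-enoate | CCOC(=O)/C=C(\I)C(C)C | intermediate
4 | 3-acetyl-3-methyloxolan-2-one (α-acetyl-α-methyl-γ-butyrolactone) | CC(=O)C1(C)CCOC1=O | starting material
5 | 5-bromo-3-methylpentan-2-one | CC(=O)C(C)CCBr | intermediate
6 | 2-(4-bromobutan-2-yl)-2-methyl-1,3-dioxolane | CC1(OCCO1)C(C)CCBr | intermediate
7 | [3-(2-methyl-1,3-dioxolan-2-yl)butyl]zinc bromide | CC1(OCCO1)C(C)CC[Zn]Br | intermediate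
8 | ethyl (2E)-6-(2-methyl-1,3-dioxolan-2-yl)-3-(propan-2-yl)hept-2-enoate | CCOC(=O)/C=C(/C(C)C)CCC(C)C1(C)OCCO1 | intermediate
9 | (2E)-6-(2-methyl-1,3-dioxolan-2-yl)-3-(propan-2-yl)hept-2-en-1-ol | OC/C=C(/C(C)C)CCC(C)C1(C)OCCO1 | intermediate
10 | {(2R,3R)-3-[3-(2-methyl-1,3-dioxolan-2-yl)butyl]-3-(propan-2-yl)oxiran-2-yl}methanol | OC[C@H]1O[C@@]1(C(C)C)CCC(C)C2(C)OCCO2 | intermediate
11 | (3S)-6-(2-methyl-1,3-dioxolan-2-yl)-3-(propan-2-yl)heptane-1,3-diol | CC1(OCCO1)C(C)CC[C@@](O)(C(C)C)CCO | intermediate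
12 | (3S)-6-(2-methyl-1,3-dioxolan-2-yl)-3-(propan-2-yl)-1,3-bis(triethylsilyloxy)heptane | CC1(OCCO1)C(C)CC[C@@](O[Si](CC)(CC)CC)(C(C)C)CCO[Si](CC)(CC)CC | intermediate
13 | (3S)-6-(2-methyl-1,3-dioxolan-2-yl)-3-(propan-2-yl)-3-(triethylsilyloxy)heptanal | CC1(OCCO1)C(C)CC[C@@](O[Si](CC)(CC)CC)(C(C)C)CC=O | intermediate
14 | (1E)-1-bromoprop-1-ene | C/C=C/Br | starting material
15 | (1E)-prop-1-en-1-yllithium | C/C=C/[Li] | intermediate
16 | (2E,6S)-9-(2-methyl-1,3-dioxolan-2-yl)-6-(propan-2-yl)-6-(triethylsilyloxy)dec-2-en-4-ol (carbinol epimers) | CC1(OCCO1)C(C)CC[C@@](O[Si](CC)(CC)CC)(C(C)C)CC(O)/C=C/C | intermediate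
17 | (2E,6S)-9-(2-methyl-1,3-dioxolan-2-yl)-6-(propan-2-yl)-6-(triethylsilyloxy)dec-2-en-4-one | CC1(OCCO1)C(C)CC[C@@](O[Si](CC)(CC)CC)(C(C)C)CC(=O)/C=C/C | intermediate
18 | (6S,9E)-3-methyl-6-(propan-2-yl)-6-(triethylsilyloxy)undec-9-ene-2,8-dione | CC(=O)C(C)CC[C@@](O[Si](CC)(CC)CC)(C(C)C)CC(=O)/C=C/C | intermediate
19 | (6S,9E)-3-chloro-3-methyl-6-(propan-2-yl)-6-(triethylsilyloxy)undec-9-ene-2,8-dione | CC(=O)C(C)(Cl)CC[C@@](O[Si](CC)(CC)CC)(C(C)C)CC(=O)/C=C/C | intermediate
20 | (6R,7Z,9E)-2,8-bis(tert-butyldimethylsilyloxy)-3-chloro-3-methyl-6-(propan-2-yl)-6-(triethylsilyloxy)undeca-1,7,9-triene | C=C(O[Si](C)(C)C(C)(C)C)C(C)(Cl)CC[C@@](O[Si](CC)(CC)CC)(C(C)C)/C=C(O[Si](C)(C)C(C)(C)C)/C=C/C | intermediate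
21 | (6R,7Z,9E)-2,8-bis(tert-butyldimethylsilyloxy)-3-methyl-6-(propan-2-yl)-6-(triethylsilyloxy)undeca-1,7,9-trien-3-ylium perchlorate (2-siloxyallyl cation) | C=C(O[Si](C)(C)C(C)(C)C)[C+](C)CC[C@@](O[Si](CC)(CC)CC)(C(C)C)/C=C(O[Si](C)(C)C(C)(C)C)/C=C/C.[O-]Cl(=O)(=O)=O | intermediate
22 | (1S,4R,5S)-6-(tert-butyldimethylsilyloxy)-1,8-dimethyl-4-(propan-2-yl)-4-(triethylsilyloxy)bicyclo[5.3.0]dec-6-en-10-one (C8 epimers) | O=C1CC(C)C=C(O[Si](C)(C)C(C)(C)C)[C@@H]2[C@]1(C)CC[C@@]2(O[Si](CC)(CC)CC)C(C)C | intermediate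
23 | (1S,4R,5R)-4-hydroxy-1,8-dimethyl-4-(propan-2-yl)bicyclo[5.3.0]decane-6,10-dione (C8 epimers) | O=C1CC(C)CC(=O)[C@@H]2[C@]1(C)CC[C@@]2(O)C(C)C | intermediate
24 | (1S,4R,5S,6S)-4,6-dihydroxy-1,8-dimethyl-4-(propan-2-yl)bicyclo[5.3.0]decan-10-one (C8 epimers) | O=C1CC(C)C[C@H](O)[C@@H]2[C@]1(C)CC[C@@]2(O)C(C)C | intermediate
25 | (1S,4R,5S,6S)-4-hydroxy-1,8-dimethyl-10-oxo-4-(propan-2-yl)bicyclo[5.3.0]decan-6-yl benzoate (C8 epimers) | O=C1CC(C)C[C@H](OC(=O)c3ccccc3)[C@@H]2[C@]1(C)CC[C@@]2(O)C(C)C | intermediate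
26 | (1S,4R,5S,6S)-1,8-dimethyl-4-(propan-2-yl)-4,10-bis(trimethylsilyloxy)bicyclo[5.3.0]dec-9-en-6-yl benzoate (C8 epimers) | C[Si](C)(C)OC1=CC(C)C[C@H](OC(=O)c3ccccc3)[C@@H]2[C@]1(C)CC[C@@]2(O[Si](C)(C)C)C(C)C | intermediate
27 | (1S,4R,5S,6S)-1,8-dimethyl-10-oxo-4-(propan-2-yl)-4-(trimethylsilyloxy)bicyclo[5.3.0]dec-8-en-6-yl benzoate | O=C1C=C(C)C[C@H](OC(=O)c3ccccc3)[C@@H]2[C@]1(C)CC[C@@]2(O[Si](C)(C)C)C(C)C | intermediate
28 | (1S,4R,5S,6S)-4-hydroxy-1,8-dimethyl-10-oxo-4-(propan-2-yl)bicyclo[5.3.0]dec-8-en-6-yl benzoate | O=C1C=C(C)C[C@H](OC(=O)c3ccccc3)[C@@H]2[C@]1(C)CC[C@@]2(O)C(C)C | intermediate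
29 | (1S,4R,5S,6S,10S)-4,10-dihydroxy-1,8-dimethyl-4-(propan-2-yl)bicyclo[5.3.0]dec-8-en-6-yl benzoate | O[C@H]1C=C(C)C[C@H](OC(=O)c3ccccc3)[C@@H]2[C@]1(C)CC[C@@]2(O)C(C)C | intermediate
30 | angelic acid, (2Z)-2-methylbut-2-enoic acid | C/C=C(/C)C(=O)O | starting material
31 | CNP0397959.1, (1S,4R,5S,6S,10R)-4-hydroxy-1,8-dimethyl-10-[(2Z)-2-methylbut-2-enoyloxy]-4-(propan-2-yl)bicyclo[5.3.0]dec-8-en-6-yl benzoate | C/C=C(/C)C(=O)O[C@@H]1C=C(C)C[C@H](OC(=O)c2ccccc2)[C@@H]2[C@]1(C)CC[C@@]2(O)C(C)C | target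

**Step count and risks**
Total: 23 steps. Longest linear sequence: 21 steps (steps 3–23 from 4; equally steps 1, 2 and 5–23 from 1); the two branches meet in step 5.

Steps most likely to fail:

1. Step 16. The cascade may stop after the first bond (capture of the cation at C5 only, then loss of silyl), close onto C6 in a (3+2) sense, ionise the allylic C4–O bond, or give partly cis-fused material. Fallback, making the two bonds in sequence: setting out from 20, the same AgClO4 ionisation is quenched cold with dilute aqueous acid so that the C1–C5 alkylation product is isolated as the acetyl/propenyl-ketone cyclopentane F1. Intramolecular Michael addition of the acetyl enolate (C9) onto the propenyl ketone (C8) with KOtBu in THF/tBuOH at 0 °C should close ring B to the diketone silyl ether F2; the reversible Michael step and the enolisable C5 allow equilibration toward the trans fusion. HF in MeCN then returns to 23.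

2. Step 14. Chlorination may also occur at C5 or C9, chlorine may add across the enone, and the HCl formed may cleave the tertiary silyl ether. Fallback, chlorinating a regiodefined silyl enol ether before the enone exists: setting out from 16, PPTS in wet acetone frees the ketone to give the keto alcohol F3. TMSCl, NaI and Et3N in MeCN should give the thermodynamic tetrasubstituted silyl enol ether together with the C-O silyl ether, the bis(trimethylsilyl) compound F4. NCS in THF at 0 °C with a citric acid work-up chlorinates C1 and frees the carbinol, giving the chloro ketone alcohol F5 (the isolated alkene is inert to NCS). Dess–Martin oxidation then returns to 19.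

3. Step 23. Substitution at the neopentylic allylic C10 may be slow, so that elimination to a diene or SN2′ attack at C8 competes. Fallback, setting C10 by reagent control and acylating with retention: setting out from 28, Corey–Bakshi–Shibata reduction with (S)-2-methyl-CBS-oxazaborolidine and catecholborane in toluene at −78 °C should deliver hydride to the methyl-bearing face (quaternary C1 taken as the large group) and give the (10R)-alcohol F6. Yamaguchi esterification with angelic acid 30 (2,4,6-trichlorobenzoyl chloride, Et3N, toluene, then F6, 80 °C, no DMAP to avoid Z to E isomerisation) then comes back at 31.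

**Further compounds**
F1 | step 16 | (2E)-1-[(1R,2S,5R)-2-acetyl-2-methyl-5-(propan-2-yl)-5-(triethylsilyloxy)cyclopentyl]but-2-en-1-one | C/C=C/C(=O)[C@@H]1[C@](C(C)=O)(C)CC[C@@]1(O[Si](CC)(CC)CC)C(C)C
F2 | step 16 | (1S,4R,5R)-1,8-dimethyl-4-(propan-2-yl)-4-(triethylsilyloxy)bicyclo[5.3.0]decane-6,10-dione (plan numbering) | O=C1CC(C)CC(=O)[C@@H]2[C@]1(C)CC[C@@]2(O[Si](CC)(CC)CC)C(C)C
F3 | step 14 | (6S,9E)-8-hydroxy-3-methyl-6-(propan-2-yl)-6-(triethylsilyloxy)undec-9-en-2-one | CC(=O)C(C)CC[C@@](O[Si](CC)(CC)CC)(C(C)C)CC(O)/C=C/C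
F4 | step 14 | (6S,9E)-3-methyl-6-(propan-2-yl)-6-(triethylsilyloxy)-2,8-bis(trimethylsilyloxy)undeca-2,9-diene | CC(O[Si](C)(C)C)=C(C)CC[C@@](O[Si](CC)(CC)CC)(C(C)C)CC(O[Si](C)(C)C)/C=C/C
F5 | step 14 | (6S,9E)-3-chloro-8-hydroxy-3-methyl-6-(propan-2-yl)-6-(triethylsilyloxy)undec-9-en-2-one | CC(=O)C(C)(Cl)CC[C@@](O[Si](CC)(CC)CC)(C(C)C)CC(O)/C=C/C
F6 | step 23 | (1S,4R,5S,6S,10R)-4,10-dihydroxy-1,8-dimethyl-4-(propan-2-yl)bicyclo[5.3.0]dec-8-en-6-yl benzoate | O[C@@H]1C=C(C)C[C@H](OC(=O)c3ccccc3)[C@@H]2[C@]1(C)CC[C@@]2(O)C(C)C
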